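## Structural features

1. The target is an achiral C24H16O10 polyphenol with four rings. These are a 2-hydroxy-1,4-naphthoquinone (quinone ring B = C1–C4, C4a, C8a; benzenoid ring A = C4a, C5–C8, C8a), a resorcinol ring C (C1′–C6′) and a 4-hydroxy-2H-pyran-2-one ring D (O1″–C6″).
2. Rings A and C are joined through one ketone carbon (C6–CO–C1′). Rings C and D are joined through one methylene group (C6′–CH2–C6″).
3. There is no stereocentre, and the twisted diaryl ketone is not expected to be configurationally stable, so nothing stereochemical has to be set.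
4. The ketone has four ortho substituents: C5–CH3 and C7–OH on ring A, C2′–OH and C6′–CH2 on ring C. Ring A keeps a single hydrogen (C8–H) and carries CH3, aroyl and OH on three neighbouring carbons.
5. The fragile groups are the hydroxyquinone (nucleophiles, reductants, base with air), the pyranone (hard nucleophiles at C2″ and C6″, nucleophilic C3″ when O-4″ is free), the doubly activated CH2 and five acidic OH groups.
6. The real difficulty is twofold. The first part is the tetra-ortho-substituted benzophenone. The second is the position of O-2 relative to ring A: O-2 and O-7 are both conjugated to C4=O, which is the polarity-mismatched isomer for any cycloaddition or nucleophilic oxygenation.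
7. The key step exploits the six atoms O-2′, C2′, C1′, CO, C6 and C5(CH3). These are the atoms O1, C8a, C4a, C4, C3 and C2(CH3) of a 2-methylchromone. C7(OH)–C8H is then an enol two-carbon arm on chromone C3, and C8a–C4a is a quinone C=C bond.
8. In one sentence: ring A is closed by a Diels–Alder reaction of a 3-(1-ethoxyvinyl)-2-methylchromone with 2,5-dichlorobenzoquinone, and the adduct aromatises by opening the chromone, so the benzophenone is released and never made by attack on its carbonyl group.

## Logic of the disconnections

**20 ⇒ 19.** The bonds cut are four O–alkyl bonds (benzyl at O-2 and O-4″, ethyl at O-7, methyl at O-4′). All four ethers fall to one Lewis acid, and the product is stable to acid. All five acidic OH groups but one stay masked until the end. The forward step must cleave a vinylogous benzyl ester on ring D and an unactivated aryl methyl ether without touching the quinone.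

**19 ⇒ 18.** The bond cut is C2–O. C2–Cl in 18 is a vinylogous acyl chloride, and it marks C2 without ambiguity. An oxygen donor already on the dienophile would oppose the orientation the key step needs. The gain is a symmetric, commercial dienophile. The forward step needs ipso addition–elimination to outrun attack at C3. It must also run before O-7 is unmasked, because a C7 aryloxide would deactivate C4=O and with it C2.

**18 ⇒ 14 + 15 (key).** The bonds cut are C8–C8a and C4a–C5 of ring A. In the same retrosynthetic move the O-2′–C5 bond is re-made, which folds the benzophenone back into the pyranone ring of 14. Every bond to the ketone carbon then exists before the carbonyl group becomes crowded. The CH3/aroyl/OH/H sequence of ring A is written into the diene. The whole naphthoquinone, the hindered ketone and the free 2′-OH appear in one operation from a bicyclic heterocycle and a C6 quinone, with no redox adjustment. The forward step needs a (4+2) cycloaddition on a tetrasubstituted, acyl-bearing diene with full regiocontrol, followed by two eliminations in the right order.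

**14 ⇒ 12 + 13.** The bond cut is C3–C(vinyl) of the chromone, which becomes C6–C7 of the target. A cross-coupling puts the enol ether in place with no choice of enolisation site. Enolising a 3-acetyl-2-methylchromone could instead involve the vinylogous C2 methyl group. The gain is a two-carbon commercial reagent. The forward step must couple at a vinyl iodide flanked by CH3 and C=O and handle an acid-sensitive product.

**12 ⇒ 11.** The bonds cut are O1–C2 and C3–I. An ortho-methoxyaryl ynone closes onto an iodonium-activated triple bond and loses its methyl group. Ring closure, unmasking of O-2′ and installation of the coupling handle are therefore one step. The electrophilic iodine must prefer the alkyne to ring C and to C3″ of ring D.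

**11 ⇒ 8 + 9.** The bond cut is C1′–CO. This bond is made while the acyl partner is a rod-shaped alkynoyl cation, so the future congestion is absent. The gain is a C4 acid and a symmetric 3,5-dimethoxybenzyl unit. Acylation must occur ortho to the CH2 group (para to one OMe) and not between the two OMe groups.

**8 ⇒ 7.** The bond cut is O-4″–benzyl. A benzyl vinylogous ester survives acid, ICl, palladium and heat, and falls to BBr3, whereas a methyl ether at this position is known to be reluctant. Alkylation must go to O-4″ and not to C3″ or O-2″.

**7 ⇒ 5.** The bond cut is the lactone C2″–O1″. Neutral thermolysis of 5 delivers an acylketene that lactonises on its own enol, so ring D forms without base. The price is one molecule of acetone lost.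

**5 ⇒ 1 + 2.** The bond cut is C5″–C6″ (acyl carbon to the γ-carbon of 2). It joins two commercial compounds and brings in all carbons of ring D. The γ-acylation of a dienolate must beat deprotonation of the arylacetyl donor.

## Other disconnections considered

**Alternative 1:** This is the first that comes to mind, a cut at C6–CO.
- **Forward key step:** bromine–lithium exchange on 2-bromo-3,5,6,8-tetramethoxy-1-methylnaphthalene A1 and addition to methyl 2-(2-formyl-3,5-dimethoxyphenyl)acetate A2 give the diaryl carbinol A3. Oxidation of A3, construction of ring D from the ester, oxidative demethylation of ring B and global demethylation would follow.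
- **Structure:** both partners carry two ortho substituents, so the most crowded bond of the molecule is built head-on in a bimolecular step.
- **Compatibility:** the aryllithium tolerates neither the ester nor the acidic CH2 group. Ring D must therefore be built afterwards with strong base on the hindered ketone.
- **Step economy:** A1 needs its own regiocontrolled naphthalene synthesis, and three redox corrections are added.

**Alternative 2:** The cut is at both C1′–CO and C6′–CH2.
- **Forward key step:** the aryne released from 3,5-dimethoxy-2-(trimethylsilyl)phenyl triflate A5 inserts into the CO–CH2 bond of the β-keto ester A4 and gives the 2-aroylphenylacetate A6.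
- **In its favour:** the idea is attractive and the aryne polarity is right.
- **Mechanism:** the aryl anion must add to a mesityl-type carbonyl group shielded on both faces by C5–CH3 and the C7 alkoxy group. Proton transfer (plain α-arylation) should outrun closure of the four-membered ring.
- **Step economy:** A4 demands the same separate naphthalene synthesis, and ring D still has to be built with base after the ketone.

**Alternative 3:** The cut is at C1′–C2′ and C5′–C6′, so ring C is built from open-chain carbons.
- **Forward key step:** a Diels–Alder reaction of the naphthyl alkynyl ketone A7 with 1-methoxy-1,3-bis(trimethylsilyloxy)buta-1,3-diene A8, followed by aromatisation, gives the resorcinol A9.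
- **In its favour:** the polarity is matched and the slim alkyne solves the ketone problem.
- **Structure:** the propargylic CH2 of A7 lies between an ynone and a pyranone and should isomerise readily to allenyl or dienyl ketones, which would blur the regiochemistry.
- **Scope:** the step does nothing for ring A, half of the problem, which again needs a full naphthalene synthesis and a late oxidation to the quinone.

Key step: step 7

Assumption: the target is taken in the drawn tautomeric form (2-hydroxy-1,4-naphthoquinone, 4-hydroxy-2H-pyran-2-one). Rotation about the two aryl–CO bonds is taken as fast, so no stereochemical element has to be set.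

## Route

Step 1
Reactants: 1 3,5-dimethoxyphenylacetic acid; 2 2,2,6-trimethyl-4H-1,3-dioxin-4-one
Product: 5 6-[3-(3,5-dimethoxyphenyl)-2-oxopropyl]-2,2-dimethyl-4H-1,3-dioxin-4-one, via acyl imidazolide 3 (not isolated), via lithium dienolate 4 (not isolated)
Conditions: 1, CDI, THF, rt; separately 2 (2.2 equiv), LiN(SiMe3)2 (2.2 equiv), THF, –78 °C; combine, –78 → –20 °C; 1 M HCl
Reagents that add atoms: 1,1'-carbonyldiimidazole, O=C(n1ccnc1)n1ccnc1 (imidazolyl group of 3); lithium bis(trimethylsilyl)amide, [Li+].C[Si](C)(C)[N-][Si](C)(C)C (lithium of 4)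
Why: Claisen-type γ-acylation of a dioxinone dienolate by an acyl imidazolide, a standard entry to keto-dioxinones. The second equivalent of 4 takes up the acidic proton of the product and returns to 2 on quenching.

Step 2
Reactants: 5 6-[3-(3,5-dimethoxyphenyl)-2-oxopropyl]-2,2-dimethyl-4H-1,3-dioxin-4-one
Product: 7 6-(3,5-dimethoxybenzyl)-4-hydroxy-2H-pyran-2-one, via acylketene 6 (not isolated)
Conditions: PhMe, 110 °C
Reagents that add atoms: none
Why: Thermal retro-(4+2) loss of acetone gives the acylketene, and the enol oxygen of its δ-ketone adds to the ketene carbon to close the six-membered lactone. The conditions are neutral, so the acidic CH2 groups are not disturbed.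

Step 3
Reactants: 7 6-(3,5-dimethoxybenzyl)-4-hydroxy-2H-pyran-2-one
Product: 8 4-(benzyloxy)-6-(3,5-dimethoxybenzyl)-2H-pyran-2-one
Conditions: BnBr, K2CO3, DMF, rt → 50 °C
Reagents that add atoms: benzyl bromide, BrCc1ccccc1
Why: Williamson-type O-alkylation of the pyronate, which with carbonate in a dipolar solvent should go mainly to O-4. The benzyl group blocks the nucleophilic C3 position towards the quinone of step 7.

Step 4
Reactants: 8 4-(benzyloxy)-6-(3,5-dimethoxybenzyl)-2H-pyran-2-one; 9 but-2-ynoic acid
Product: 11 1-{2-[(4-benzyloxy-2-oxo-2H-pyran-6-yl)methyl]-4,6-dimethoxyphenyl}but-2-yn-1-one, via mixed anhydride 10 (not isolated)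
Conditions: 9, (CF3CO)2O, CH2Cl2, 0 °C; then 8, 0 °C → rt
Reagents that add atoms: trifluoroacetic anhydride, O=C(OC(=O)C(F)(F)F)C(F)(F)F (trifluoroacetyl group of 10)
Why: Friedel–Crafts acylation with an acyl trifluoroacetate, which transfers the less electron-poor (alkynoyl) acyl group. As with 3,5-dimethoxyphenylacetates, attack should occur para to one OMe and ortho to the CH2 group rather than between the two OMe groups. The benzyl vinylogous ester should behave like a benzyl ester towards CF3CO2H.

Step 5
Reactants: 11 1-{2-[(4-benzyloxy-2-oxo-2H-pyran-6-yl)methyl]-4,6-dimethoxyphenyl}but-2-yn-1-one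
Product: 12 5-[(4-benzyloxy-2-oxo-2H-pyran-6-yl)methyl]-3-iodo-7-methoxy-2-methyl-4H-chromen-4-one
Conditions: ICl (1.2 equiv), CH2Cl2, –78 °C; aq. Na2S2O3
Reagents that add atoms: iodine monochloride, ClI
Why: Electrophilic iodocyclisation of a 2-methoxyaryl ynone. The ortho-methoxy oxygen attacks the iodonium-activated alkyne in the 6-endo-dig mode and chloride removes the methyl group from the oxonium ion. At –78 °C the alkyne should react before the acyl-deactivated ring C or C3 of the pyranone.

Step 6
Reactants: 12 5-[(4-benzyloxy-2-oxo-2H-pyran-6-yl)methyl]-3-iodo-7-methoxy-2-methyl-4H-chromen-4-one; 13 tributyl(1-ethoxyvinyl)stannane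
Product: 14 5-[(4-benzyloxy-2-oxo-2H-pyran-6-yl)methyl]-3-(1-ethoxyvinyl)-7-methoxy-2-methyl-4H-chromen-4-one
Conditions: 13 (1.3 equiv), Pd(PPh3)4 (5 mol %), CuI (10 mol %), 1,4-dioxane, 90 °C; Et3N-deactivated SiO2
Reagents that add atoms: none
Why: Stille coupling of a 3-iodochromone, a good partner for oxidative addition to zerovalent palladium, with the usual acetyl-anion equivalent. The enol ether is kept, which fixes the diene constitution without any enolisation step.

Step 7
Reactants: 14 5-[(4-benzyloxy-2-oxo-2H-pyran-6-yl)methyl]-3-(1-ethoxyvinyl)-7-methoxy-2-methyl-4H-chromen-4-one; 15 2,5-dichloro-1,4-benzoquinone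
Product: 18 6-{2-[(4-benzyloxy-2-oxo-2H-pyran-6-yl)methyl]-6-hydroxy-4-methoxybenzoyl}-2-chloro-7-ethoxy-5-methylnaphthalene-1,4-dione, via cycloadduct 16 (not isolated), via dihydronaphthoquinone 17 (not isolated)
Conditions: 15 (1.5 equiv), NaHCO3 (3 equiv), 4 Å MS, PhMe, 80 °C, Ar, dark
Reagents that add atoms: none
Why: Proposed new method: 14 is a 1-aryloxy-1-methyl-3-ethoxybuta-1,3-diene whose C1 oxygen is the ring oxygen of a chromone, so the closest known reaction type is the Diels–Alder/aromatisation sequence of 1,3-dioxygenated butadienes and vinylketene acetals with halobenzoquinones, whereas a normal-demand cycloaddition across C2 of a chromone and a 3-vinyl terminus that ends in loss of the pyranone ring has not been shown for this substrate class. The (4+2) cycloaddition, suprafacial on both partners and asynchronous with the CH2–CH bond leading, joins the vinyl CH2 to the C–H carbon of 15 and chromone C2 to the C–Cl carbon and so closes ring A as the cyclohexene of 16. Enolisation of the ring-fusion C–H expels chloride (E1cB) and restores the quinone in 17; removal of one proton of the C8 methylene group, which is allylic to the quinone and vinylogous to the ketone, then pushes the aryloxide off C5 (vinylogous E1cB), which breaks the former O1–C2 bond, aromatises ring A and sets the 2′-phenol free, so that chloride and aryloxide carry off both oxidation equivalents and no oxidant is needed. The ketone carbon is a spectator throughout, so its four ortho substituents, which would block any addition to it, cost nothing. Regioselectivity is needed and has two sources: the ethoxy group makes the CH2 terminus the nucleophilic end of the diene, and in haloquinones this end goes to the unsubstituted carbon beside C–Cl, while the twofold symmetry of 15 makes its two C=C bonds equivalent and leaves the second chlorine at C2, next to the carbonyl group on the C8 side. The diene has its methyl group inside and its oxygen outside, the same geometry as the 1-methoxy-1-methyl-3-silyloxybutadienes derived from (E)-4-methoxypent-3-en-2-one, which are competent dienes, and the electron-poor 15 offsets the pull of the C4 carbonyl group. The three sp3 centres of 16 (cis ring fusion from the suprafacial addition, methyl-bearing centre from the endo or exo approach) are all erased in the same flask, so no stereocontrol is required. Chemoselectivity rests on the much lower diene reactivity of the 4-benzyloxypyranone at 80 °C, on the excess of 15, which keeps 18 from acting as a second dienophile, and on NaHCO3, which takes up HCl before it can hydrolyse the enol ether but is too weak to hold the new phenol as its aryloxide.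

Step 8
Reactants: 18 6-{2-[(4-benzyloxy-2-oxo-2H-pyran-6-yl)methyl]-6-hydroxy-4-methoxybenzoyl}-2-chloro-7-ethoxy-5-methylnaphthalene-1,4-dione
Product: 19 2-(benzyloxy)-6-{2-[(4-benzyloxy-2-oxo-2H-pyran-6-yl)methyl]-6-hydroxy-4-methoxybenzoyl}-7-ethoxy-5-methylnaphthalene-1,4-dione
Conditions: BnOH (3 equiv), K2CO3 (2.5 equiv), MeCN, 0 °C → rt, Ar; dil. HCl
Reagents that add atoms: benzyl alcohol, OCc1ccccc1
Why: Addition–elimination on a 2-halo-1,4-naphthoquinone (vinylogous acyl chloride). Only attack at C2 has a leaving group, and O-7 is still a neutral ether, so C4=O and C2 keep their electrophilicity. Any alkoxide exchange at O-4″ of the pyranone is degenerate because the nucleophile is also benzyloxide.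

Step 9
Reactants: 19 2-(benzyloxy)-6-{2-[(4-benzyloxy-2-oxo-2H-pyran-6-yl)methyl]-6-hydroxy-4-methoxybenzoyl}-7-ethoxy-5-methylnaphthalene-1,4-dione
Product: 20 6-{2,4-dihydroxy-6-[(4-hydroxy-2-oxo-2H-pyran-6-yl)methyl]benzoyl}-2,7-dihydroxy-5-methylnaphthalene-1,4-dione (target)
Conditions: BBr3 (12 equiv), CH2Cl2, –78 °C → rt; H2O
Reagents that add atoms: none
Why: Lewis-acid ether cleavage. The two benzyl vinylogous esters and the ketone-chelated 7-ethyl ether should fall first and the 4′-methyl ether at room temperature. The quinone, pyranone and diaryl ketone are inert to BBr3.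

## Compound list

| No. | Name | SMILES | Role |
|---|---|---|---|
| 1 | 3,5-dimethoxyphenylacetic acid | COc1cc(CC(=O)O)cc(OC)c1 | starting material |
| 2 | 2,2,6-trimethyl-4H-1,3-dioxin-4-one | CC1=CC(=O)OC(C)(C)O1 | starting material |
| 3 | 2-(3,5-dimethoxyphenyl)-1-(imidazol-1-yl)ethanone | COc1cc(CC(=O)n2ccnc2)cc(OC)c1 | intermediate |
| 4 | lithium 2,2-dimethyl-6-methylidene-6H-1,3-dioxin-4-olate | [Li+].C=C1C=C([O-])OC(C)(C)O1 | intermediate |
| 5 | 6-[3-(3,5-dimethoxyphenyl)-2-oxopropyl]-2,2-dimethyl-4H-1,3-dioxin-4-one | COc1cc(CC(=O)CC2=CC(=O)OC(C)(C)O2)cc(OC)c1 | intermediate |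
| 6 | 6-(3,5-dimethoxyphenyl)-3,5-dioxohex-1-en-1-one (acylketene) | O=C=CC(=O)CC(=O)Cc1cc(OC)cc(OC)c1 | intermediate |
| 7 | 6-(3,5-dimethoxybenzyl)-4-hydroxy-2H-pyran-2-one | COc1cc(Cc2cc(O)cc(=O)o2)cc(OC)c1 | intermediate |
| 8 | 4-(benzyloxy)-6-(3,5-dimethoxybenzyl)-2H-pyran-2-one | COc1cc(Cc2cc(OCc3ccccc3)cc(=O)o2)cc(OC)c1 | intermediate |
| 9 | but-2-ynoic acid | CC#CC(=O)O | starting material |
| 10 | but-2-ynoic trifluoroacetic anhydride | CC#CC(=O)OC(=O)C(F)(F)F | intermediate |
| 11 | 1-{2-[(4-benzyloxy-2-oxo-2H-pyran-6-yl)methyl]-4,6-dimethoxyphenyl}but-2-yn-1-one | CC#CC(=O)c1c(OC)cc(OC)cc1Cc1cc(OCc2ccccc2)cc(=O)o1 | intermediate |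
| 12 | 5-[(4-benzyloxy-2-oxo-2H-pyran-6-yl)methyl]-3-iodo-7-methoxy-2-methyl-4H-chromen-4-one | Cc1oc2cc(OC)cc(Cc3cc(OCc4ccccc4)cc(=O)o3)c2c(=O)c1I | intermediate |
| 13 | tributyl(1-ethoxyvinyl)stannane | C=C(OCC)[Sn](CCCC)(CCCC)CCCC | starting material |
| 14 | 5-[(4-benzyloxy-2-oxo-2H-pyran-6-yl)methyl]-3-(1-ethoxyvinyl)-7-methoxy-2-methyl-4H-chromen-4-one | C=C(OCC)c1c(C)oc2cc(OC)cc(Cc3cc(OCc4ccccc4)cc(=O)o3)c2c1=O | intermediate |
| 15 | 2,5-dichloro-1,4-benzoquinone | O=C1C=C(Cl)C(=O)C=C1Cl | starting material |
| 16 | Diels–Alder adduct of 14 and 15: linear tetracycle (ring C, chromanone, new cyclohexene, enedione) with angular CH3 on the former chromone C2, angular Cl beside it and an ethoxy-substituted C=C. Racemic, cis ring fusion, methyl-bearing centre left open | O=C1c2c(Cc3cc(OCc4ccccc4)cc(=O)o3)cc(OC)cc2OC2(C)C1=C(OCC)C[C@@H]1C(=O)C(Cl)=CC(=O)[C@@]12Cl | intermediate |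
| 17 | product of HCl loss from 16: 5,8-dihydro-1,4-naphthoquinone whose C5 bears CH3 and the aryl oxygen still bridging to ring C (racemic) | O=C1c2c(Cc3cc(OCc4ccccc4)cc(=O)o3)cc(OC)cc2OC2(C)C1=C(OCC)CC1=C2C(=O)C=C(Cl)C1=O | intermediate |
| 18 | 6-{2-[(4-benzyloxy-2-oxo-2H-pyran-6-yl)methyl]-6-hydroxy-4-methoxybenzoyl}-2-chloro-7-ethoxy-5-methylnaphthalene-1,4-dione | Cc1c(C(=O)c2c(O)cc(OC)cc2Cc2cc(OCc3ccccc3)cc(=O)o2)c(OCC)cc2c1C(=O)C=C(Cl)C2=O | intermediate |
| 19 | 2-(benzyloxy)-6-{2-[(4-benzyloxy-2-oxo-2H-pyran-6-yl)methyl]-6-hydroxy-4-methoxybenzoyl}-7-ethoxy-5-methylnaphthalene-1,4-dione | Cc1c(C(=O)c2c(O)cc(OC)cc2Cc2cc(OCc3ccccc3)cc(=O)o2)c(OCC)cc2c1C(=O)C=C(OCc1ccccc1)C2=O | intermediate |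
| 20 | 6-{2,4-dihydroxy-6-[(4-hydroxy-2-oxo-2H-pyran-6-yl)methyl]benzoyl}-2,7-dihydroxy-5-methylnaphthalene-1,4-dione | Cc1c(C(=O)c2c(O)cc(O)cc2Cc2cc(O)cc(=O)o2)c(O)cc2c1C(=O)C=C(O)C2=O | target |

## Step count and least certain steps

Total step count: 9. Longest linear sequence: 9 (steps 1–9, from 1).

**Step 7 (key step, proposed new method).**
- **What may go wrong:**
  - The cycloaddition may be too slow, because the inside methyl group twists the diene out of plane and the C4 carbonyl group lowers its donor strength.
  - A 1,5-hydrogen shift from the C2 methyl group to the vinyl terminus could give an exocyclic diene that adds to the quinone faster and leads to a ring-closed xanthone skeleton.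
  - Michael-type attack could be followed by re-aromatisation of the quinone ring to a hydroquinone.
  - Traces of HCl could hydrolyse the enol ether.
  - After ring opening, the 2′-oxygen could displace ethoxide at C7.
- **Fallback:** this uses known chemistry, the Diels–Alder reaction of an open-chain 2-silyloxy-1,3-diene with a haloquinone. It sets out from 11 and comes back at 20. Formal hydration of the triple bond of 11 (Et2NH, then aqueous AcOH in the same flask) should give the 1-arylbutane-1,3-dione F1. Knoevenagel condensation with acetaldehyde (piperidine, AcOH, CH2Cl2, 0 °C) should give the 2-ethylidene-1,3-diketone F2, whose isomers can interconvert; the isomer with CH3 trans to the acetyl arm is drawn. TBSOTf and Et3N should give the 2-(tert-butyldimethylsilyloxy)penta-1,3-diene F3. With 15 (2.5 equiv, NaHCO3, PhMe, 80 °C) the sequence is cycloaddition in the same orientation, loss of HCl, tautomerisation of the dihydronaphthoquinone to the hydroquinone and oxidation by the second equivalent of 15. Acidic work-up should then give the 2-chloro-7-hydroxynaphthoquinone F4. EtI and K2CO3 give the 7-ethyl ether F5, and the conditions of step 8 give the 2-benzyl ether F6. The conditions of step 9 also cleave the extra 2′-methyl ether and give 20.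

**Step 4.**
- **What may go wrong:** acid may add across the triple bond of the product or of the mixed anhydride. Acylation may occur between the two methoxy groups or at C3 of the pyranone. The ynone may oligomerise.
- **Fallback:** the C1′–CO bond is made by nucleophilic addition instead of acylation. It sets out from 8 and comes back at 11. Vilsmeier–Haack formylation (POCl3, DMF) should give the 2,4-dimethoxy-6-(pyranonylmethyl)benzaldehyde F7. 1-Propynylmagnesium bromide at –78 °C should give the racemic propargylic alcohol F8, and MnO2 gives 11.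

**Step 6.**
- **What may go wrong:** oxidative addition or transmetalation may be slow at an iodide flanked by CH3 and C=O. Protodestannylation may consume the tin reagent. The enol ether may be lost by hydrolysis during purification.
- **Fallback:** it sets out from 12 and comes back at 14, with no new compound. It is a Heck vinylation with ethyl vinyl ether under cationic conditions (Pd(OAc)2, 1,3-bis(diphenylphosphino)propane, AgOTf, Et3N, DMF). Insertion then places the chromone on the oxygen-bearing carbon of the vinyl ether and β-hydride elimination gives 14 directly, without tin.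

**Step 8.**
- **What may go wrong:** attack at C3 followed by redox exchange between adduct and quinone. The pyranone may be opened by alkoxide. The 2′-aryloxide may compete as nucleophile, either between molecules at C2 or within the molecule at C7 with loss of ethoxide.
- **Fallback:** the C2 oxygen is brought in with the dienophile, so no substitution is needed. It sets out from 14 and comes back at 20. Oxidation of commercial 1-bromo-2,4,5-trimethoxybenzene F9 with (NH4)2Ce(NO3)6 in aqueous MeCN should give 2-bromo-5-methoxy-1,4-benzoquinone F10. With 14 under the conditions of step 7 this should give the 2-methoxynaphthoquinone F11, and the conditions of step 9 give 20. The price is that the methoxy group opposes the directing effect of bromine in the cycloaddition, which is why this is not the first choice.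

## Further compounds

F1 | step 7 | 1-{2-[(4-benzyloxy-2-oxo-2H-pyran-6-yl)methyl]-4,6-dimethoxyphenyl}butane-1,3-dione | CC(=O)CC(=O)c1c(OC)cc(OC)cc1Cc1cc(OCc2ccccc2)cc(=O)o1
F2 | step 7 | (Z)-1-{2-[(4-benzyloxy-2-oxo-2H-pyran-6-yl)methyl]-4,6-dimethoxyphenyl}-2-ethylidenebutane-1,3-dione | C/C=C(/C(C)=O)C(=O)c1c(OC)cc(OC)cc1Cc1cc(OCc2ccccc2)cc(=O)o1
F3 | step 7 | 3-aroyl-2-(tert-butyldimethylsilyloxy)penta-1,3-diene derived from F2 | C/C=C(/C(=C)O[Si](C)(C)C(C)(C)C)C(=O)c1c(OC)cc(OC)cc1Cc1cc(OCc2ccccc2)cc(=O)o1
F4 | step 7 | 6-{2-[(4-benzyloxy-2-oxo-2H-pyran-6-yl)methyl]-4,6-dimethoxybenzoyl}-2-chloro-7-hydroxy-5-methylnaphthalene-1,4-dione | Cc1c(C(=O)c2c(OC)cc(OC)cc2Cc2cc(OCc3ccccc3)cc(=O)o2)c(O)cc2c1C(=O)C=C(Cl)C2=O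
F5 | step 7 | 6-{2-[(4-benzyloxy-2-oxo-2H-pyran-6-yl)methyl]-4,6-dimethoxybenzoyl}-2-chloro-7-ethoxy-5-methylnaphthalene-1,4-dione | Cc1c(C(=O)c2c(OC)cc(OC)cc2Cc2cc(OCc3ccccc3)cc(=O)o2)c(OCC)cc2c1C(=O)C=C(Cl)C2=O
F6 | step 7 | 2-(benzyloxy)-6-{2-[(4-benzyloxy-2-oxo-2H-pyran-6-yl)methyl]-4,6-dimethoxybenzoyl}-7-ethoxy-5-methylnaphthalene-1,4-dione | Cc1c(C(=O)c2c(OC)cc(OC)cc2Cc2cc(OCc3ccccc3)cc(=O)o2)c(OCC)cc2c1C(=O)C=C(OCc1ccccc1)C2=O
F7 | step 4 | 2-[(4-benzyloxy-2-oxo-2H-pyran-6-yl)methyl]-4,6-dimethoxybenzaldehyde | O=Cc1c(OC)cc(OC)cc1Cc1cc(OCc2ccccc2)cc(=O)o1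
F8 | step 4 | 1-{2-[(4-benzyloxy-2-oxo-2H-pyran-6-yl)methyl]-4,6-dimethoxyphenyl}but-2-yn-1-ol (racemic) | CC#CC(O)c1c(OC)cc(OC)cc1Cc1cc(OCc2ccccc2)cc(=O)o1
F0 | step 6 | none | none
F9 | step 8 | 1-bromo-2,4,5-trimethoxybenzene | COc1cc(OC)c(OC)cc1Br
F10 | step 8 | 2-bromo-5-methoxy-1,4-benzoquinone | COC1=CC(=O)C(Br)=CC1=O
F11 | step 8 | 6-{2-[(4-benzyloxy-2-oxo-2H-pyran-6-yl)methyl]-6-hydroxy-4-methoxybenzoyl}-7-ethoxy-2-methoxy-5-methylnaphthalene-1,4-dione | Cc1c(C(=O)c2c(O)cc(OC)cc2Cc2cc(OCc3ccccc3)cc(=O)o2)c(OCC)cc2c1C(=O)C=C(OC)C2=O
A1 | alternative 1 | 2-bromo-3,5,6,8-tetramethoxy-1-methylnaphthalene | Cc1c(Br)c(OC)cc2c(OC)c(OC)cc(OC)c12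
A2 | alternative 1 | methyl 2-(2-formyl-3,5-dimethoxyphenyl)acetate | COC(=O)Cc1cc(OC)cc(OC)c1C=O
A3 | alternative 1 | methyl 2-{2-[hydroxy(3,5,6,8-tetramethoxy-1-methylnaphthalen-2-yl)methyl]-3,5-dimethoxyphenyl}acetate (racemic) | COC(=O)Cc1cc(OC)cc(OC)c1C(O)c1c(C)c2c(OC)cc(OC)c(OC)c2cc1OC
A4 | alternative 2 | methyl 3-oxo-3-(3,5,6,8-tetramethoxy-1-methylnaphthalen-2-yl)propanoate | COC(=O)CC(=O)c1c(C)c2c(OC)cc(OC)c(OC)c2cc1OC
A5 | alternative 2 | 3,5-dimethoxy-2-(trimethylsilyl)phenyl trifluoromethanesulfonate | COc1cc(OC)c([Si](C)(C)C)c(OS(=O)(=O)C(F)(F)F)c1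
A6 | alternative 2 | methyl 2-[3,5-dimethoxy-2-(3,5,6,8-tetramethoxy-1-methyl-2-naphthoyl)phenyl]acetate | COC(=O)Cc1cc(OC)cc(OC)c1C(=O)c1c(C)c2c(OC)cc(OC)c(OC)c2cc1OC
A7 | alternative 3 | 4-(4-methoxy-2-oxo-2H-pyran-6-yl)-1-(3,5,6,8-tetramethoxy-1-methylnaphthalen-2-yl)but-2-yn-1-one | COc1cc(CC#CC(=O)c2c(C)c3c(OC)cc(OC)c(OC)c3cc2OC)oc(=O)c1
A8 | alternative 3 | 1-methoxy-1,3-bis(trimethylsilyloxy)buta-1,3-diene | COC(O[Si](C)(C)C)=CC(=C)O[Si](C)(C)C
A9 | alternative 3 | 6-[3,5-dihydroxy-2-(3,5,6,8-tetramethoxy-1-methyl-2-naphthoyl)benzyl]-4-methoxy-2H-pyran-2-one | COc1cc(Cc2cc(O)cc(O)c2C(=O)c2c(C)c3c(OC)cc(OC)c(OC)c3cc2OC)oc(=O)c1
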